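**Retrosynthetic overview**
1. The target comes from its tribenzyl-protected form (ring B benzyl ester and two benzyl ethers) by a final hydrogenolysis.
2. The pyranone ring of the isocoumarin is the only ring that is built (both benzene rings are bought); it is closed last but one by carboxylate-directed ruthenium C–H annulation of a 2-aryloxy-4-methoxybenzoic acid with a hexanoyl sulfoxonium ylide.
3. The ring B 2-oxoheptyl chain comes from lateral lithiation of the ring B ortho-toluate methyl group and acylation with the Weinreb amide of hexanoic acid.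
4. The hindered diaryl ether bond is made by a proposed new rhodium-carbenoid O–H insertion: ring B is a masked hydroquinone (C2–OH para to C5–O), so a ring B para-quinone diazide is inserted into the phenol O–H of methyl 4-methoxysalicylate.
5. The quinone diazide comes from orsellinic acid by selective benzylation, para azo coupling with reduction, and diazotization.

Assumption: the target SMILES has no stereocentre and no stereogenic double bond, so the compound is achiral and the single-enantiomer requirement is met by the constitution alone.
Labels used below: ring A is the methoxy-bearing ring that becomes the isocoumarin; ring B is the orsellinate ring, numbered C1 (carboxyl-bearing carbon), C2 and C4 (oxygens), C5 (ether oxygen), C6 (methyl, later 2-oxoheptyl).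

**Route**

Step 1
Reactants: 1 orsellinic acid (2,4-dihydroxy-6-methylbenzoic acid)
Product: 2 benzyl 4-(benzyloxy)-2-hydroxy-6-methylbenzoate
Conditions: BnBr (2.1 equiv), K2CO3 (2.2 equiv), acetone, reflux
Reagents that add atoms: benzyl bromide, BrCc1ccccc1
Why: Carboxylate O-alkylation and Williamson etherification of the more acidic, non-chelated C4 phenol go first, while the C2 phenol is held in a hydrogen bond to the carbonyl group and stays free (chemoselective SN2 benzylation).

Step 2
Reactants: 2 benzyl 4-(benzyloxy)-2-hydroxy-6-methylbenzoate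
Product: 4 benzyl 5-amino-4-(benzyloxy)-2-hydroxy-6-methylbenzoate, via azo compound 3 (not isolated)
Conditions: 4-BrC6H4N2BF4 (1.05 equiv), NaOH (1.1 equiv), THF/H2O, 0 °C; then Na2S2O4 (4 equiv), THF/H2O, 50 °C
Reagents that add atoms: 4-bromobenzenediazonium tetrafluoroborate, Brc1ccc([N+]#N)cc1.F[B-](F)(F)F
Why: Azo coupling of the phenolate takes place para to the free C2 oxygen (C5, the resorcinol 4-type position, also ortho to the C4 ether), and dithionite then cleaves the N=N bond to the para-aminophenol without touching the benzyl groups (azo coupling followed by reductive azo cleavage).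

Step 3
Reactants: 4 benzyl 5-amino-4-(benzyloxy)-2-hydroxy-6-methylbenzoate
Product: 5 benzyl 4-(benzyloxy)-3-diazo-2-methyl-6-oxocyclohexa-1,4-diene-1-carboxylate (ring B para-quinone diazide)
Conditions: t-BuONO (1.3 equiv), AcOH (20 mol %), MeCN/THF, 0 °C, dark
Reagents that add atoms: tert-butyl nitrite, CC(C)(C)ON=O
Why: Diazotization of a para-aminophenol gives the diazonium phenolate, which is the isolable zwitterionic para-quinone diazide (diazotization).

Step 4
Reactants: 5 ring B para-quinone diazide; 6 methyl 2-hydroxy-4-methoxybenzoate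
Product: 7 benzyl 4-(benzyloxy)-2-hydroxy-5-[5-methoxy-2-(methoxycarbonyl)phenoxy]-6-methylbenzoate
Conditions: Rh2(esp)2 (2 mol %; esp = α,α,α′,α′-tetramethyl-1,3-benzenedipropanoate), 6 (3 equiv), PhCF3, 70 °C, slow addition of 5 over 6 h, dark, argon
Reagents that add atoms: none
Why: Proposed new method: the dirhodium tetracarboxylate (divalent rhodium) expels N2 from 5 to give a quinoid rhodium carbene whose carbene carbon (ring B C5) is strongly electrophilic because attack on it restores aromaticity, the phenol oxygen of 6 (in excess) adds to give an oxonium ylide, and proton transfer to the C2 oxygen releases the para-hydroxy diaryl ether, so the tri-ortho-substituted C5–O–aryl bond is formed ipso-specifically under neutral conditions; the closest known reaction type is rhodium-carbenoid O–H insertion of diazo carbonyl compounds into phenols and alcohols (together with carbene transfer from quinone diazides to alcohols and arenes), which has not been shown for a fully substituted quinone diazide and a hydrogen-bonded salicylate phenol.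

Step 5
Reactants: 7 benzyl 4-(benzyloxy)-2-hydroxy-5-[5-methoxy-2-(methoxycarbonyl)phenoxy]-6-methylbenzoate
Product: 8 benzyl 2,4-bis(benzyloxy)-5-[5-methoxy-2-(methoxycarbonyl)phenoxy]-6-methylbenzoate
Conditions: BnBr (1.5 equiv), K2CO3 (2 equiv), DMF, 60 °C
Reagents that add atoms: benzyl bromide, BrCc1ccccc1
Why: Williamson etherification of the chelated C2 phenol needs only mild heating and protects it so that no phenoxide interferes with the later amide-base step.

Step 6
Reactants: 8 benzyl 2,4-bis(benzyloxy)-5-[5-methoxy-2-(methoxycarbonyl)phenoxy]-6-methylbenzoate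
Product: 9 benzyl 2,4-bis(benzyloxy)-5-(2-carboxy-5-methoxyphenoxy)-6-methylbenzoate
Conditions: LiOH·H2O (4 equiv), THF/H2O, 45 °C; then 1 M HCl to pH 3
Reagents that add atoms: lithium hydroxide, [Li+].[OH-]
Why: Saponification (BAc2) attacks only the ring A methyl ester, which has one ortho substituent, while the ring B benzyl ester is shielded by two ortho substituents and survives.

Step 7
Reactants: 9 benzyl 2,4-bis(benzyloxy)-5-(2-carboxy-5-methoxyphenoxy)-6-methylbenzoate; 10 N-methoxy-N-methylhexanamide
Product: 11 benzyl 2,4-bis(benzyloxy)-5-(2-carboxy-5-methoxyphenoxy)-6-(2-oxoheptyl)benzoate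
Conditions: LiN(iPr)2 (3.2 equiv, commercial solution), THF, −78 °C, 1 h; then 10 (1.5 equiv), −78 to −40 °C; 1 M HCl quench
Reagents that add atoms: none
Why: After deprotonation of the carboxylic acid, lateral lithiation of the ring B methyl group ortho to the ester gives a benzylic anion that acylates the Weinreb amide to a stable chelated adduct, which releases the ketone only on quench (lateral lithiation and Weinreb ketone synthesis).

Step 8
Reactants: 12 hexanoyl chloride; 13 trimethylsulfoxonium iodide
Product: 15 1-(dimethyl-oxo-lambda6-sulfanylidene)heptan-2-one (hexanoyl sulfoxonium ylide), via dimethylsulfoxonium methylide 14 (not isolated)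
Conditions: 13 (2.2 equiv), KOtBu (2.2 equiv), THF, reflux, 2 h; then 12 (1.0 equiv), 0 °C to rt
Reagents that add atoms: none
Why: Deprotonation gives the sulfoxonium methylide, which is C-acylated by the acid chloride while a second equivalent takes up the HCl (acylation of a Corey–Chaykovsky ylide).

Step 9
Reactants: 11 benzyl 2,4-bis(benzyloxy)-5-(2-carboxy-5-methoxyphenoxy)-6-(2-oxoheptyl)benzoate; 15 hexanoyl sulfoxonium ylide
Product: 16 benzyl 2,4-bis(benzyloxy)-5-[(6-methoxy-1-oxo-3-pentyl-1H-isochromen-8-yl)oxy]-6-(2-oxoheptyl)benzoate
Conditions: [RuCl2(p-cymene)]2 (5 mol %), NaOAc (30 mol %), 15 (1.5 equiv), CF3CH2OH, 80 °C, 16 h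
Reagents that add atoms: none
Why: Carboxylate-assisted C–H ruthenation (divalent ruthenium) at the only free ortho position of ring A, carbene formation from the ylide with loss of DMSO, migratory insertion and protodemetalation give the ortho-(2-oxoheptyl) acid, which cyclodehydrates to the 3-pentylisocoumarin, while the ring B keto ester has no free acid and stays open (carboxylate-directed C–H activation and annulation with a sulfoxonium ylide, a reaction type established for simpler benzoic acids).

Step 10
Reactants: 16 benzyl 2,4-bis(benzyloxy)-5-[(6-methoxy-1-oxo-3-pentyl-1H-isochromen-8-yl)oxy]-6-(2-oxoheptyl)benzoate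
Product: 17 beta-collatolic acid
Conditions: H2 (1 atm), 10 % Pd/C, EtOAc, rt, stopped after uptake of 3 equiv H2; filtered and concentrated below 30 °C
Reagents that add atoms: none
Why: Catalytic hydrogenolysis cleaves the two benzyl ethers and the benzyl ester under neutral conditions faster than it saturates the trisubstituted, conjugated enol-lactone double bond, and it leaves the ketone, the methyl ether and the diaryl ether untouched.

**Compound list**
1 | orsellinic acid (2,4-dihydroxy-6-methylbenzoic acid) | Cc1cc(O)cc(O)c1C(=O)O | starting material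
2 | benzyl 4-(benzyloxy)-2-hydroxy-6-methylbenzoate | Cc1cc(OCc2ccccc2)cc(O)c1C(=O)OCc1ccccc1 | intermediate
3 | benzyl 4-(benzyloxy)-5-[(E)-(4-bromophenyl)diazenyl]-2-hydroxy-6-methylbenzoate (azo compound) | Cc1c(/N=N/c2ccc(Br)cc2)c(OCc2ccccc2)cc(O)c1C(=O)OCc1ccccc1 | intermediate
4 | benzyl 5-amino-4-(benzyloxy)-2-hydroxy-6-methylbenzoate | Cc1c(N)c(OCc2ccccc2)cc(O)c1C(=O)OCc1ccccc1 | intermediate
5 | benzyl 4-(benzyloxy)-3-diazo-2-methyl-6-oxocyclohexa-1,4-diene-1-carboxylate (ring B para-quinone diazide) | CC1=C(C(=O)OCc2ccccc2)C(=O)C=C(OCc2ccccc2)C1=[N+]=[N-] | intermediate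
6 | methyl 2-hydroxy-4-methoxybenzoate | COC(=O)c1ccc(OC)cc1O | starting material
7 | benzyl 4-(benzyloxy)-2-hydroxy-5-[5-methoxy-2-(methoxycarbonyl)phenoxy]-6-methylbenzoate | COC(=O)c1ccc(OC)cc1Oc1c(C)c(C(=O)OCc2ccccc2)c(O)cc1OCc1ccccc1 | intermediate
8 | benzyl 2,4-bis(benzyloxy)-5-[5-methoxy-2-(methoxycarbonyl)phenoxy]-6-methylbenzoate | COC(=O)c1ccc(OC)cc1Oc1c(C)c(C(=O)OCc2ccccc2)c(OCc2ccccc2)cc1OCc1ccccc1 | intermediate
9 | benzyl 2,4-bis(benzyloxy)-5-(2-carboxy-5-methoxyphenoxy)-6-methylbenzoate | OC(=O)c1ccc(OC)cc1Oc1c(C)c(C(=O)OCc2ccccc2)c(OCc2ccccc2)cc1OCc1ccccc1 | intermediate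
10 | N-methoxy-N-methylhexanamide | CCCCCC(=O)N(C)OC | starting material
11 | benzyl 2,4-bis(benzyloxy)-5-(2-carboxy-5-methoxyphenoxy)-6-(2-oxoheptyl)benzoate | OC(=O)c1ccc(OC)cc1Oc1c(CC(=O)CCCCC)c(C(=O)OCc2ccccc2)c(OCc2ccccc2)cc1OCc1ccccc1 | intermediate
12 | hexanoyl chloride | CCCCCC(Cl)=O | starting material
13 | trimethylsulfoxonium iodide | C[S+](C)(C)=O.[I-] | starting material
14 | dimethylsulfoxonium methylide | C=S(C)(C)=O | intermediate
15 | 1-(dimethyl-oxo-lambda6-sulfanylidene)heptan-2-one (hexanoyl sulfoxonium ylide) | CCCCCC(=O)C=S(C)(C)=O | intermediate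
16 | benzyl 2,4-bis(benzyloxy)-5-[(6-methoxy-1-oxo-3-pentyl-1H-isochromen-8-yl)oxy]-6-(2-oxoheptyl)benzoate | CCCCCc1cc2cc(OC)cc(Oc3c(CC(=O)CCCCC)c(C(=O)OCc4ccccc4)c(OCc4ccccc4)cc3OCc3ccccc3)c2c(=O)o1 | intermediate
17 | beta-collatolic acid, 2,4-dihydroxy-5-[(6-methoxy-1-oxo-3-pentyl-1H-isochromen-8-yl)oxy]-6-(2-oxoheptyl)benzoic acid | CCCCCC(=O)Cc1c(Oc2cc(OC)cc3cc(CCCCC)oc(=O)c23)c(O)cc(O)c1C(=O)O | target

**Step count and risks**
Total step count: 10. Longest linear sequence: 9 steps (steps 1 to 7, then 9 and 10, from compound 1); step 8 is a one-step side branch.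

The three steps most likely to fail:

Step 4 (the proposed new O–H insertion). The carbenoid could instead arylate a ring carbon of 6, attack the phenyl ring of the neighbouring benzyl ether, or dimerise. The fallback uses known chemistry, sets out from compound 2 and comes back to the route at compound 8. Compound 2 is benzylated at the C2 hydroxyl (BnBr, K2CO3, DMF, 60 °C) to benzyl 2,4-bis(benzyloxy)-6-methylbenzoate F1. Electrophilic bromination with N-bromosuccinimide in MeCN at 0 °C then goes to C5 (para to the C2 ether, next to the methyl group) and gives benzyl 2,4-bis(benzyloxy)-5-bromo-6-methylbenzoate F2. A classical copper-mediated Ullmann ether coupling of F2 with phenol 6 (CuI 20 mol %, picolinic acid 40 mol %, K3PO4, DMSO, 110 °C) gives 8, and steps 6 to 10 follow unchanged.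

Step 9 (ruthenium annulation on a crowded, polyfunctional acid). The ortho-aryloxy acid may react slowly, and the ring B keto ester may interfere. The fallback sets out from compound 11 and comes back at compound 16; it replaces carbene insertion by an oxidative Heck-type manifold. Hept-1-yne and acetic acid are joined by gold-catalysed Markovnikov hydroacyloxylation (Ph3PAuCl/AgOTf 2 mol %, toluene, 60 °C) to hept-1-en-2-yl acetate F3. Acid 11 and F3 are then annulated under oxidative rhodium catalysis ([Cp*RhCl2]2 2.5 mol %, Cp* = pentamethylcyclopentadienyl; Cu(OAc)2·H2O 2 equiv; t-AmOH, 110 °C): carboxylate-directed ortho C–H alkenylation is followed by acyl-transfer lactonisation with loss of acetic acid, which gives 16.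

Step 10 (hydrogenolysis). The enol-lactone C3=C4 bond of the isocoumarin may be partly saturated before the hindered benzyl ester is gone. The fallback sets out from compound 16 and comes back at compound 17; it replaces reduction by Lewis-acid dealkylation. BCl3 (6 equiv) with pentamethylbenzene (9 equiv) as benzyl-cation scavenger in CH2Cl2 at −78 °C, followed by an aqueous THF quench, cleaves the two aryl benzyl ethers and the benzyl ester with no reducing agent present, so the double bond cannot be touched, and at this temperature the non-chelated aryl methyl ether is kept. No new compound is made on this path (F0).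

**Further compounds**
F1 | step 4 | benzyl 2,4-bis(benzyloxy)-6-methylbenzoate | Cc1cc(OCc2ccccc2)cc(OCc2ccccc2)c1C(=O)OCc1ccccc1
F2 | step 4 | benzyl 2,4-bis(benzyloxy)-5-bromo-6-methylbenzoate | Cc1c(Br)c(OCc2ccccc2)cc(OCc2ccccc2)c1C(=O)OCc1ccccc1
F3 | step 9 | hept-1-en-2-yl acetate | CCCCCC(=C)OC(C)=O
F0 | step 10 | none | none
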